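## Retrosynthetic overview

1. The target comes from a 7,8-bis-silylated lactone that already carries the (2S,3S)-epoxyangelate on O9: desilylation, then acetylation of the secondary C8–OH.
2. Key step: the ten-membered carbocycle (ring A) and the α-methylene-γ-lactone (ring B) form together. An open-chain alkenyl bromide/aldehyde closes C5–C6 by an intramolecular Nozaki–Hiyama–Kishi reaction, and the new C6 alkoxide lactonises onto the methyl acrylate on C7.
3. The open chain comes from a C9–C10 Nozaki–Hiyama–Kishi union of a (Z)-alkenyl iodide/(E)-alkenyl bromide diene with a C9 aldehyde, followed by esterification of the new C9–OH with the epoxy acid.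
4. The C6–C9/C11–C13 core comes from L-erythrulose (C8 from the pool) and α-vinylalumination with methyl propiolate (C7). C7, C9 and C6 are each set by Felkin–Anh induction relayed from C8.
5. Ring order: the epoxide (ring C) is made first on the side-chain acid by Sharpless epoxidation; rings A and B form simultaneously in the key step.

Assumption: germacranolide numbering is used (lactone O on C6, C12 carbonyl, C13 methylene, C14 on C10, C15 on C4), and the SMILES is read as 6S,7S,8S,9S, 1(10)Z, 4E with a (2S,3S)-epoxyangelate.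

## Route

Step 1
Reactants: 1 pent-4-yn-1-ol
Product: 3 (4E)-5-bromo-4-methylpent-4-en-1-ol, via alkenyldimethylalane 2 (not isolated)
Conditions: AlMe3, Cp2ZrCl2 (cat.), CH2Cl2, 0 °C to rt; then NBS, THF, −30 to 0 °C
Reagents that add atoms: trimethylaluminium, C[Al](C)C; N-bromosuccinimide, O=C1CCC(=O)N1Br
Why: Negishi zirconium-catalysed carboalumination adds methyl and aluminium syn across the alkyne (aluminium terminal), and bromodealumination with retention gives the E-alkenyl bromide that becomes C4=C5.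

Step 2
Reactants: 3 (4E)-5-bromo-4-methylpent-4-en-1-ol
Product: 4 (4E)-5-bromo-4-methylpent-4-enal
Conditions: Dess–Martin periodinane, CH2Cl2, 0 °C to rt
Reagents that add atoms: none
Why: Dess–Martin oxidation takes the primary alcohol to the aldehyde without touching the alkenyl bromide.

Step 3
Reactants: 4 (4E)-5-bromo-4-methylpent-4-enal; 5 ethyltriphenylphosphonium iodide
Product: 9 (1E,5Z)-1-bromo-6-iodo-2-methylhepta-1,5-diene, via ethylidenetriphenylphosphorane 6 (not isolated), via (1-iodoethyl)triphenylphosphonium iodide 7 (not isolated), via (1-iodoethylidene)triphenylphosphorane 8 (not isolated)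
Conditions: 5, n-BuLi, THF, rt; I2, −78 °C; NaN(SiMe3)2, −20 °C; then 4, −78 °C to rt
Reagents that add atoms: iodine, [I][I]
Why: Stork–Zhao-type Wittig olefination with the α-iodo ylide gives the 2-iodoalkene with iodine cis to the chain (Z), which fixes the cis C1=C10 geometry.

Step 4
Reactants: 10 methyl angelate [methyl (2Z)-2-methylbut-2-enoate]
Product: 11 (2Z)-2-methylbut-2-en-1-ol
Conditions: i-Bu2AlH, CH2Cl2, −78 °C
Reagents that add atoms: none
Why: Hydride 1,2-reduction of the enoate gives the allylic alcohol with the Z-alkene retained.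

Step 5
Reactants: 11 (2Z)-2-methylbut-2-en-1-ol
Product: 12 [(2R,3S)-2,3-dimethyloxiran-2-yl]methanol
Conditions: Ti(OiPr)4 (cat.), D-(−)-diethyl tartrate (cat.), t-BuOOH, 4 Å molecular sieves, CH2Cl2, −20 °C
Reagents that add atoms: tert-butyl hydroperoxide, CC(C)(C)OO
Why: Sharpless asymmetric epoxidation: the D-(−)-tartrate catalyst delivers oxygen to the face opposite to the one used by L-(+)-tartrate (which gives 2S,3S epoxides from E-2-alkenols), so the Z-alkene gives the cis-epoxide as its (2R,3S) enantiomer.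

Step 6
Reactants: 12 [(2R,3S)-2,3-dimethyloxiran-2-yl]methanol
Product: 13 (2S,3S)-2,3-dimethyloxirane-2-carboxylic acid
Conditions: RuCl3 (cat.), NaIO4, EtOAc/MeCN/H2O, rt
Reagents that add atoms: sodium periodate, [Na+].[O-]I(=O)(=O)=O; water, O
Why: Sharpless RuCl3/NaIO4 oxidation takes the primary alcohol to the acid without touching the epoxide, and the C2 descriptor changes from R to S only because the priorities change.

Step 7
Reactants: 14 L-erythrulose [(3S)-1,3,4-trihydroxybutan-2-one]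
Product: 15 (3S)-1,3,4-tris[(triethylsilyl)oxy]butan-2-one
Conditions: Et3SiCl, imidazole, DMF, 0 °C
Reagents that add atoms: chlorotriethylsilane, CC[Si](Cl)(CC)CC
Why: Exhaustive silylation under mild base keeps the C3 stereocentre of L-erythrulose, which becomes C8 of the target.

Step 8
Reactants: 15 (3S)-1,3,4-tris[(triethylsilyl)oxy]butan-2-one; 16 methyl propiolate
Product: 18 methyl (3S,4S)-3-hydroxy-2-methylidene-4,5-bis[(triethylsilyl)oxy]-3-{[(triethylsilyl)oxy]methyl}pentanoate, via [1-(methoxycarbonyl)ethenyl]diisobutylalane 17 (not isolated)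
Conditions: i-Bu2AlH, N-methylmorpholine N-oxide, THF, 0 °C; 16; then 15, 0 °C to rt
Reagents that add atoms: none
Why: Tsuda–Ramachandran vinylalumination: 1,4-hydroalumination of the propiolate gives the α-aluminated acrylate, which adds to the activated ketone (Baylis–Hillman-type adduct) anti to the non-chelating C8 silyloxy group (Felkin–Anh), setting C7 with the 7,8-syn relationship.

Step 9
Reactants: 18 methyl (3S,4S)-3-hydroxy-2-methylidene-4,5-bis[(triethylsilyl)oxy]-3-{[(triethylsilyl)oxy]methyl}pentanoate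
Product: 19 methyl (3S,4S)-2-methylidene-3,4,5-tris[(triethylsilyl)oxy]-3-{[(triethylsilyl)oxy]methyl}pentanoate
Conditions: Et3SiOTf, 2,6-lutidine, CH2Cl2, −78 to 0 °C
Reagents that add atoms: triethylsilyl trifluoromethanesulfonate, CC[Si](CC)(CC)OS(=O)(=O)C(F)(F)F
Why: Silyl triflate silylation caps the tertiary alcohol so that neither later chromium coupling can chelate to O7.

Step 10
Reactants: 19 methyl (3S,4S)-2-methylidene-3,4,5-tris[(triethylsilyl)oxy]-3-{[(triethylsilyl)oxy]methyl}pentanoate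
Product: 20 methyl (3S,4R)-2-methylidene-5-oxo-3,4-bis[(triethylsilyl)oxy]-3-{[(triethylsilyl)oxy]methyl}pentanoate
Conditions: (COCl)2 (1.1 equiv), DMSO, CH2Cl2, −78 to −40 °C; Et3N
Reagents that add atoms: none
Why: Swern oxidation converts a primary triethylsilyl ether directly into the aldehyde, and the C9 ether reacts ahead of the neopentyl C6 ether (next to quaternary C7) and of the secondary and tertiary ethers.

Step 11
Reactants: 20 methyl (3S,4R)-2-methylidene-5-oxo-3,4-bis[(triethylsilyl)oxy]-3-{[(triethylsilyl)oxy]methyl}pentanoate; 9 (1E,5Z)-1-bromo-6-iodo-2-methylhepta-1,5-diene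
Product: 21 methyl (3S,4S,5S,6Z,10E)-11-bromo-5-hydroxy-6,10-dimethyl-2-methylidene-3,4-bis[(triethylsilyl)oxy]-3-{[(triethylsilyl)oxy]methyl}undeca-6,10-dienoate
Conditions: CrCl2, NiCl2 (cat.), DMSO, rt
Reagents that add atoms: none
Why: Nozaki–Hiyama–Kishi coupling: zerovalent nickel inserts into C–I far faster than into C–Br, the alkenylchromium keeps its Z geometry, and it adds to the aldehyde anti to the C8 silyloxy group (Felkin–Anh), giving the 8,9-anti C9 carbinol.

Step 12
Reactants: 21 methyl (3S,4S,5S,6Z,10E)-11-bromo-5-hydroxy-6,10-dimethyl-2-methylidene-3,4-bis[(triethylsilyl)oxy]-3-{[(triethylsilyl)oxy]methyl}undeca-6,10-dienoate; 13 (2S,3S)-2,3-dimethyloxirane-2-carboxylic acid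
Product: 23 methyl (3S,4S,5S,6Z,10E)-11-bromo-5-{[(2S,3S)-2,3-dimethyloxirane-2-carbonyl]oxy}-6,10-dimethyl-2-methylidene-3,4-bis[(triethylsilyl)oxy]-3-{[(triethylsilyl)oxy]methyl}undeca-6,10-dienoate, via Yamaguchi mixed anhydride 22 (not isolated)
Conditions: 13, 2,4,6-Cl3C6H2COCl, Et3N, THF; then 21, DMAP, toluene, rt
Reagents that add atoms: none
Why: Yamaguchi esterification acylates the only free hydroxyl (hindered, allylic C9–OH) with the α,α-disubstituted epoxy acid and touches no stereocentre.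

Step 13
Reactants: 23 methyl (3S,4S,5S,6Z,10E)-11-bromo-5-{[(2S,3S)-2,3-dimethyloxirane-2-carbonyl]oxy}-6,10-dimethyl-2-methylidene-3,4-bis[(triethylsilyl)oxy]-3-{[(triethylsilyl)oxy]methyl}undeca-6,10-dienoate
Product: 24 methyl (3R,4S,5S,6Z,10E)-11-bromo-5-{[(2S,3S)-2,3-dimethyloxirane-2-carbonyl]oxy}-3-formyl-6,10-dimethyl-2-methylidene-3,4-bis[(triethylsilyl)oxy]undeca-6,10-dienoate
Conditions: (COCl)2, DMSO, CH2Cl2, −78 to −30 °C; Et3N
Reagents that add atoms: none
Why: Swern oxidation of the remaining primary triethylsilyl ether gives the C6 aldehyde directly, so no free C6 alcohol ever exists next to the acrylate ester to lactonise prematurely (the C3 descriptor changes by priority only).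

Step 14
Reactants: 24 methyl (3R,4S,5S,6Z,10E)-11-bromo-5-{[(2S,3S)-2,3-dimethyloxirane-2-carbonyl]oxy}-3-formyl-6,10-dimethyl-2-methylidene-3,4-bis[(triethylsilyl)oxy]undeca-6,10-dienoate
Product: 26 (6S,7S,8S,9S,1(10)Z,4E)-9-{[(2S,3S)-2,3-dimethyloxirane-2-carbonyl]oxy}-7,8-bis[(triethylsilyl)oxy]germacra-1(10),4,11(13)-trien-6,12-olide, via ten-membered hydroxy ester 25 (not isolated)
Conditions: CrCl2 (excess), NiCl2 (cat.), DMSO/THF, 0.003 M, slow addition, rt to 45 °C; aq. NH4Cl
Reagents that add atoms: none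
Why: Intramolecular Nozaki–Hiyama–Kishi coupling closes C5–C6 with retention of the E-alkene and sets C6 by Felkin–Anh attack anti to the C7 silyloxy group with the flat acrylate arm as the small substituent (6,7-anti, trans-fused), and the trivalent chromium alkoxide then attacks the methyl ester five-exo to close the α-methylene-γ-lactone in the same flask (tandem coupling/lactonisation).

Step 15
Reactants: 26 (6S,7S,8S,9S,1(10)Z,4E)-9-{[(2S,3S)-2,3-dimethyloxirane-2-carbonyl]oxy}-7,8-bis[(triethylsilyl)oxy]germacra-1(10),4,11(13)-trien-6,12-olide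
Product: 27 (1(10)Z,4E)-9-{[(2S,3S)-2,3-dimethyloxirane-2-carbonyl]oxy}-7,8-dihydroxygermacra-1(10),4,11(13)-trien-6,12-olide (geometry as in 26; CIP 6S,7R,8S,9S)
Conditions: HF·pyridine, pyridine, THF, 0 °C to rt
Reagents that add atoms: none
Why: Buffered fluoride desilylation cleaves the secondary and tertiary Si–O bonds while the glycidic ester, allylic ester and methylene lactone are left alone.

Step 16
Reactants: 27 (1(10)Z,4E)-9-{[(2S,3S)-2,3-dimethyloxirane-2-carbonyl]oxy}-7,8-dihydroxygermacra-1(10),4,11(13)-trien-6,12-olide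
Product: 28 (6S,7S,8S,9S,1(10)Z,4E)-8-acetoxy-9-{[(2S,3S)-2,3-dimethyloxirane-2-carbonyl]oxy}-7-hydroxygermacra-1(10),4,11(13)-trien-6,12-olide (CNP0271187.2)
Conditions: Ac2O, pyridine, DMAP (cat.), CH2Cl2, 0 °C
Reagents that add atoms: acetic anhydride, CC(=O)OC(C)=O
Why: DMAP-catalysed acetylation takes the secondary C8–OH and leaves the tertiary C7–OH free, giving the target.

## Compound list

1 | pent-4-yn-1-ol | C#CCCCO | starting material
2 | alkenyldimethylalane from 1 (O-aluminated; Al trans to the chain) | C[Al](C)OCCC/C(C)=C/[Al](C)C | intermediate (not isolated)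
3 | (4E)-5-bromo-4-methylpent-4-en-1-ol | Br/C=C(\C)CCCO | intermediate
4 | (4E)-5-bromo-4-methylpent-4-enal | Br/C=C(\C)CCC=O | intermediate
5 | ethyltriphenylphosphonium iodide | CC[P+](c1ccccc1)(c1ccccc1)c1ccccc1.[I-] | starting material
6 | ethylidenetriphenylphosphorane | CC=P(c1ccccc1)(c1ccccc1)c1ccccc1 | intermediate (not isolated)
7 | (1-iodoethyl)triphenylphosphonium iodide | CC(I)[P+](c1ccccc1)(c1ccccc1)c1ccccc1.[I-] | intermediate (not isolated)
8 | (1-iodoethylidene)triphenylphosphorane | CC(I)=P(c1ccccc1)(c1ccccc1)c1ccccc1 | intermediate (not isolated)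
9 | (1E,5Z)-1-bromo-6-iodo-2-methylhepta-1,5-diene | Br/C=C(\C)CC/C=C(/C)I | intermediate
10 | methyl angelate, methyl (2Z)-2-methylbut-2-enoate | C/C=C(/C)C(=O)OC | starting material
11 | (2Z)-2-methylbut-2-en-1-ol | C/C=C(/C)CO | intermediate
12 | [(2R,3S)-2,3-dimethyloxiran-2-yl]methanol | OC[C@@]1(C)O[C@H]1C | intermediate
13 | (2S,3S)-2,3-dimethyloxirane-2-carboxylic acid | OC(=O)[C@@]1(C)O[C@H]1C | intermediate
14 | L-erythrulose, (3S)-1,3,4-trihydroxybutan-2-one | OC[C@H](O)C(=O)CO | starting material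
15 | (3S)-1,3,4-tris[(triethylsilyl)oxy]butan-2-one | CC[Si](CC)(CC)OC[C@H](O[Si](CC)(CC)CC)C(=O)CO[Si](CC)(CC)CC | intermediate
16 | methyl propiolate | C#CC(=O)OC | starting material
17 | [1-(methoxycarbonyl)ethenyl]diisobutylalane | COC(=O)C(=C)[Al](CC(C)C)CC(C)C | intermediate (not isolated)
18 | methyl (3S,4S)-3-hydroxy-2-methylidene-4,5-bis[(triethylsilyl)oxy]-3-{[(triethylsilyl)oxy]methyl}pentanoate | CC[Si](CC)(CC)OC[C@H](O[Si](CC)(CC)CC)[C@](O)(C(=C)C(=O)OC)CO[Si](CC)(CC)CC | intermediate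
19 | methyl (3S,4S)-2-methylidene-3,4,5-tris[(triethylsilyl)oxy]-3-{[(triethylsilyl)oxy]methyl}pentanoate | CC[Si](CC)(CC)OC[C@H](O[Si](CC)(CC)CC)[C@](O[Si](CC)(CC)CC)(C(=C)C(=O)OC)CO[Si](CC)(CC)CC | intermediate
20 | methyl (3S,4R)-2-methylidene-5-oxo-3,4-bis[(triethylsilyl)oxy]-3-{[(triethylsilyl)oxy]methyl}pentanoate | O=C[C@H](O[Si](CC)(CC)CC)[C@](O[Si](CC)(CC)CC)(C(=C)C(=O)OC)CO[Si](CC)(CC)CC | intermediate
21 | methyl (3S,4S,5S,6Z,10E)-11-bromo-5-hydroxy-6,10-dimethyl-2-methylidene-3,4-bis[(triethylsilyl)oxy]-3-{[(triethylsilyl)oxy]methyl}undeca-6,10-dienoate | Br/C=C(\C)CC/C=C(/C)[C@H](O)[C@H](O[Si](CC)(CC)CC)[C@](O[Si](CC)(CC)CC)(C(=C)C(=O)OC)CO[Si](CC)(CC)CC | intermediate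
22 | (2S,3S)-2,3-dimethyloxirane-2-carboxylic 2,4,6-trichlorobenzoic anhydride | O=C(OC(=O)[C@@]1(C)O[C@H]1C)c1c(Cl)cc(Cl)cc1Cl | intermediate (not isolated)
23 | methyl (3S,4S,5S,6Z,10E)-11-bromo-5-{[(2S,3S)-2,3-dimethyloxirane-2-carbonyl]oxy}-6,10-dimethyl-2-methylidene-3,4-bis[(triethylsilyl)oxy]-3-{[(triethylsilyl)oxy]methyl}undeca-6,10-dienoate | Br/C=C(\C)CC/C=C(/C)[C@H](OC(=O)[C@@]1(C)O[C@H]1C)[C@H](O[Si](CC)(CC)CC)[C@](O[Si](CC)(CC)CC)(C(=C)C(=O)OC)CO[Si](CC)(CC)CC | intermediate
24 | methyl (3R,4S,5S,6Z,10E)-11-bromo-5-{[(2S,3S)-2,3-dimethyloxirane-2-carbonyl]oxy}-3-formyl-6,10-dimethyl-2-methylidene-3,4-bis[(triethylsilyl)oxy]undeca-6,10-dienoate | Br/C=C(\C)CC/C=C(/C)[C@H](OC(=O)[C@@]1(C)O[C@H]1C)[C@H](O[Si](CC)(CC)CC)[C@](O[Si](CC)(CC)CC)(C(=C)C(=O)OC)C=O | intermediate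
25 | ten-membered carbocyclic C6 alcohol (chromium alkoxide before work-up) still carrying the methyl acrylate on C7; configuration as in 26 | O[C@H]1/C=C(\C)CC/C=C(/C)[C@H](OC(=O)[C@@]2(C)O[C@H]2C)[C@H](O[Si](CC)(CC)CC)[C@]1(O[Si](CC)(CC)CC)C(=C)C(=O)OC | intermediate (not isolated)
26 | (6S,7S,8S,9S,1(10)Z,4E)-9-{[(2S,3S)-2,3-dimethyloxirane-2-carbonyl]oxy}-7,8-bis[(triethylsilyl)oxy]germacra-1(10),4,11(13)-trien-6,12-olide | C=C1C(=O)O[C@H]2/C=C(\C)CC/C=C(/C)[C@H](OC(=O)[C@@]3(C)O[C@H]3C)[C@H](O[Si](CC)(CC)CC)[C@]12O[Si](CC)(CC)CC | intermediate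
27 | (1(10)Z,4E)-9-{[(2S,3S)-2,3-dimethyloxirane-2-carbonyl]oxy}-7,8-dihydroxygermacra-1(10),4,11(13)-trien-6,12-olide (CIP 6S,7R,8S,9S; geometry as in 28) | C=C1C(=O)O[C@H]2/C=C(\C)CC/C=C(/C)[C@H](OC(=O)[C@@]3(C)O[C@H]3C)[C@H](O)[C@]12O | intermediate
28 | (6S,7S,8S,9S,1(10)Z,4E)-8-acetoxy-9-{[(2S,3S)-2,3-dimethyloxirane-2-carbonyl]oxy}-7-hydroxygermacra-1(10),4,11(13)-trien-6,12-olide, CNP0271187.2 | C=C1C(=O)O[C@H]2/C=C(\C)CC/C=C(/C)[C@H](OC(=O)[C@@]3(C)O[C@H]3C)[C@H](OC(C)=O)[C@]12O | target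

## Step count, longest linear sequence and risks

Total step count: 16. Longest linear sequence: 10 steps (14 to 28, steps 7–16). The diene 9 takes 3 steps and the epoxy acid 13 takes 3 steps.

Most likely to fail, first: step 14. The alkenyl bromide is a slow partner, the ring is strained and C6 selectivity rests on a Felkin–Anh argument next to a quaternary centre. If it fails, the carbocycle is closed by olefin metathesis instead, and the lactone is made one step earlier. The fallback sets out from 20. CrCl2/NiCl2 coupling with 2-bromopropene gives the isopropenyl carbinol methyl (3S,4S,5S)-5-hydroxy-6-methyl-2-methylidene-3,4-bis[(triethylsilyl)oxy]-3-{[(triethylsilyl)oxy]methyl}hept-6-enoate F1. Yamaguchi esterification with 13 gives its epoxyangelate F2, and Swern oxidation of the primary silyl ether gives the C6 aldehyde F3. (1E)-1-iodo-2-methylhexa-1,5-diene F4 (from hex-1-en-5-yne with AlMe3/Cp2ZrCl2, then I2) is coupled with F3 under CrCl2/NiCl2, and the alkoxide lactonises to the open-chain trienyl lactone F5. Ring-closing metathesis of F5 with the second-generation Grubbs catalyst (toluene, 80 °C, high dilution) forms C1=C10, cis being the favoured geometry in a ten-membered ring. This comes back to the route at 26.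

Second: step 8. The hindered ketone may not accept the vinylalane, or facial control may be poor. The fallback sets out from 15. The lithium enolate of methyl 2-(phenylselanyl)propanoate (LiN(i-Pr)2, THF, −78 °C) adds to the ketone in an aldol reaction to give the β-hydroxy selenide methyl (2RS,3S,4S)-3-hydroxy-2-methyl-2-(phenylselanyl)-4,5-bis[(triethylsilyl)oxy]-3-{[(triethylsilyl)oxy]methyl}pentanoate F6. Oxidation with H2O2/pyridine and syn-elimination of the selenoxide can only go toward the methyl group, which installs the methylidene. This comes back to the route at 18.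

Third: step 11. Both partners are hindered, and the free C9 alkoxide can close a six-membered lactone on the acrylate ester before it is acylated. The fallback sets out from 9 and 20 and skips the free alcohol. Iodine–lithium exchange on 9 (t-BuLi, Et2O, −100 °C, iodide ahead of bromide) gives [(2E,6E)-7-bromo-6-methylhepta-2,6-dien-2-yl]lithium F7. Transmetalation with CeCl3 gives dichloro[(2Z,6E)-7-bromo-6-methylhepta-2,6-dien-2-yl]cerium F8, which adds to aldehyde 20 at −78 °C (Felkin–Anh). The cerium alkoxide is acylated in the same flask with the mixed anhydride 22. This comes back to the route at 23.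

## Further compounds

F1 | step 14 | methyl (3S,4S,5S)-5-hydroxy-6-methyl-2-methylidene-3,4-bis[(triethylsilyl)oxy]-3-{[(triethylsilyl)oxy]methyl}hept-6-enoate | C=C(C)[C@H](O)[C@H](O[Si](CC)(CC)CC)[C@](O[Si](CC)(CC)CC)(C(=C)C(=O)OC)CO[Si](CC)(CC)CC
F2 | step 14 | methyl (3S,4S,5S)-5-{[(2S,3S)-2,3-dimethyloxirane-2-carbonyl]oxy}-6-methyl-2-methylidene-3,4-bis[(triethylsilyl)oxy]-3-{[(triethylsilyl)oxy]methyl}hept-6-enoate | C=C(C)[C@H](OC(=O)[C@@]1(C)O[C@H]1C)[C@H](O[Si](CC)(CC)CC)[C@](O[Si](CC)(CC)CC)(C(=C)C(=O)OC)CO[Si](CC)(CC)CC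
F3 | step 14 | methyl (3R,4S,5S)-5-{[(2S,3S)-2,3-dimethyloxirane-2-carbonyl]oxy}-3-formyl-6-methyl-2-methylidene-3,4-bis[(triethylsilyl)oxy]hept-6-enoate | C=C(C)[C@H](OC(=O)[C@@]1(C)O[C@H]1C)[C@H](O[Si](CC)(CC)CC)[C@](O[Si](CC)(CC)CC)(C(=C)C(=O)OC)C=O
F4 | step 14 | (1E)-1-iodo-2-methylhexa-1,5-diene | I/C=C(\C)CCC=C
F5 | step 14 | open-chain trienyl α-methylene-γ-lactone (C6 bearing the (1E)-2-methylhexa-1,5-dienyl group, C9 bearing isopropenyl; configuration as in 26) | C=C1C(=O)O[C@@H](/C=C(\C)CCC=C)[C@]1(O[Si](CC)(CC)CC)[C@@H](O[Si](CC)(CC)CC)[C@@H](OC(=O)[C@@]2(C)O[C@H]2C)C(C)=C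
F6 | step 8 | methyl (2RS,3S,4S)-3-hydroxy-2-methyl-2-(phenylselanyl)-4,5-bis[(triethylsilyl)oxy]-3-{[(triethylsilyl)oxy]methyl}pentanoate | CC[Si](CC)(CC)OC[C@H](O[Si](CC)(CC)CC)[C@](O)(C(C)([Se]c1ccccc1)C(=O)OC)CO[Si](CC)(CC)CC
F7 | step 11 | [(2E,6E)-7-bromo-6-methylhepta-2,6-dien-2-yl]lithium | [Li]/C(C)=C\CC/C(C)=C/Br
F8 | step 11 | dichloro[(2Z,6E)-7-bromo-6-methylhepta-2,6-dien-2-yl]cerium | Cl[Ce](Cl)/C(C)=C\CC/C(C)=C/Br
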